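**Retrosynthetic overview**

1. Target 14 ← 3-bromo-4-quinolone 13 by hydrogenolysis of the C3–Br bond; the skeleton is unchanged.
2. 13 ← 3-silyloxyindole 9 + bromoform 10. The route rests on the lone C3–H carbon of the pyridone ring, which lies between C2 (bound to N1, bearing the pentadecyl chain) and the C4 carbonyl. Removing it leaves N1–C2=C3–O of an O-silylated indoxyl, so the six-membered N-ring is made by inserting one carbene carbon into the indole C2–C3 bond.
3. 9 ← 3-bromoindole 5 by bromine–lithium exchange, oxygen transfer to the C3–Li bond and O-silylation in one flask, so the free indoxyl is never handled.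
4. 5 ← 1-methylindole 1 + 1-bromopentadecane 2 by C2 lithiation–alkylation, then C3 bromination.
5. Ring order: the benzo and five-membered rings are bought in 1; the pyridone ring is formed last (step 4) by ring expansion.

Key step: step 4

Assumption: in step 4 the silyl group of the quinolinium intermediate 12 is taken to leave as the silyl fluoride in the fluoride work-up; compounds 5 to 9 are handled under argon and used without storage.

**Route**

Step 1
Reactants: 1 1-methyl-1H-indole; 2 1-bromopentadecane
Product: 4 1-methyl-2-pentadecyl-1H-indole, via 2-lithio-1-methylindole 3 (not isolated)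
Conditions: n-BuLi (1.1 equiv), THF, 0 °C to rt; then 2, rt to 50 °C
Reagents that add atoms: none
Why: The N-methyl group leaves C2–H as the most acidic ring position, and the resulting aryllithium should displace bromide from the primary alkyl bromide (C2 lithiation followed by SN2 alkylation).

Step 2
Reactants: 4 1-methyl-2-pentadecyl-1H-indole
Product: 5 3-bromo-1-methyl-2-pentadecyl-1H-indole
Conditions: NBS (1.0 equiv), THF, −78 °C to 0 °C, dark; used directly
Reagents that add atoms: N-bromosuccinimide, O=C1CCC(=O)N1Br
Why: Electrophilic aromatic bromination at C3, the enamine carbon and the only free position of the five-membered ring; the cold, ionic conditions should avoid radical bromination of the chain.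

Step 3
Reactants: 5 3-bromo-1-methyl-2-pentadecyl-1H-indole; 6 triisopropylsilyl trifluoromethanesulfonate
Product: 9 1-methyl-2-pentadecyl-3-[(triisopropylsilyl)oxy]-1H-indole, via 3-lithio-1-methyl-2-pentadecylindole 7 (not isolated), via lithium 1-methyl-2-pentadecylindol-3-olate 8 (not isolated)
Conditions: t-BuLi (2.0 equiv), THF, −78 °C; LiOOtBu (1.05 equiv, from anhydrous t-BuOOH and n-BuLi, THF, −78 °C), −78 °C to 0 °C; then 6 (2.2 equiv), −78 °C to 0 °C; argon
Reagents that add atoms: tert-butyl hydroperoxide (used as LiOOtBu), CC(C)(C)OO; triisopropylsilyl trifluoromethanesulfonate (6), CC(C)[Si](C(C)C)(C(C)C)OS(=O)(=O)C(F)(F)F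
Why: Bromine–lithium exchange gives the C3 aryllithium (C2 is blocked, so it cannot migrate), which should attack the electrophilic peroxide oxygen of lithium tert-butyl peroxide (oxygenation of an organolithium, known for aryl- and vinyllithiums); the resulting indoxyl enolate is then silylated on oxygen by the silyl triflate.

Step 4
Reactants: 9 1-methyl-2-pentadecyl-3-[(triisopropylsilyl)oxy]-1H-indole; 10 bromoform
Product: 13 3-bromo-1-methyl-2-pentadecylquinolin-4(1H)-one, via dibromocyclopropane adduct 11 (not isolated), via 4-silyloxyquinolinium bromide 12 (not isolated)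
Conditions: CHBr3 (2.5 equiv), KOtBu (3 equiv), hexane, −30 °C to rt; then Bu4NF, THF, rt
Reagents that add atoms: bromoform (10), BrC(Br)Br
Why: Proposed new method: KOtBu deprotonates bromoform and α-elimination gives dibromocarbene, which should add in a concerted [2+1] fashion to the C2=C3 bond of 9 to give 11; ionisation of the endo bromine with disrotatory two-electron opening of the former C2–C3 bond, pushed by the nitrogen and silyloxy lone pairs, should then give the aromatic quinolinium 12, and fluoride cleaves its activated O–Si bond to leave 13 with the inserted carbon as C3–Br. The closest known reaction types are the Ciamician–Dennstedt ring expansion of indoles to 3-haloquinolines and the dihalocarbene ring expansion of cyclic silyl enol ethers to 2-halo-enones; their combination on a 3-silyloxyindole has not been shown. The three-membered ring closes by cheletropic [2+1] addition, and the six-membered pyridone ring is not closed end to end but arises by electrocyclic ring expansion of the five-membered ring. The two stereocentres of 11 are necessarily cis-fused, racemic and destroyed in the opening, so none needs control. The carbene must attack C2=C3 and not the benzo ring, and the silyl ether must outlast the alkoxide until the carbene has added: the double donor substitution makes C2=C3 by far the most nucleophilic site, the N-methyl group excludes the indolyl-anion pathway to 3H-indoles, and the bulky silyl group in cold hexane should resist tert-butoxide.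

Step 5
Reactants: 13 3-bromo-1-methyl-2-pentadecylquinolin-4(1H)-one
Product: 14 1-methyl-2-pentadecylquinolin-4(1H)-one
Conditions: H2 (1 atm), 10% Pd/C (zerovalent palladium on carbon), Et3N, MeOH/EtOAc, rt
Reagents that add atoms: none
Why: Catalytic hydrogenolysis (hydrodehalogenation) of the C3–Br bond, with Et3N taking up HBr; the vinylogous amide ring and the benzo ring should not be reduced at 1 atm.

**Compound list**

1 | 1-methyl-1H-indole | Cn1ccc2ccccc21 | starting material
2 | 1-bromopentadecane | CCCCCCCCCCCCCCCBr | starting material
3 | 2-lithio-1-methyl-1H-indole | [Li]c1cc2ccccc2n1C | intermediate (not isolated)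
4 | 1-methyl-2-pentadecyl-1H-indole | CCCCCCCCCCCCCCCc1cc2ccccc2n1C | intermediate
5 | 3-bromo-1-methyl-2-pentadecyl-1H-indole | CCCCCCCCCCCCCCCc1c(Br)c2ccccc2n1C | intermediate
6 | triisopropylsilyl trifluoromethanesulfonate | CC(C)[Si](C(C)C)(C(C)C)OS(=O)(=O)C(F)(F)F | starting material
7 | 3-lithio-1-methyl-2-pentadecyl-1H-indole | CCCCCCCCCCCCCCCc1c([Li])c2ccccc2n1C | intermediate (not isolated)
8 | lithium 1-methyl-2-pentadecyl-1H-indol-3-olate | CCCCCCCCCCCCCCCc1c([O-])c2ccccc2n1C.[Li+] | intermediate (not isolated)
9 | 1-methyl-2-pentadecyl-3-[(triisopropylsilyl)oxy]-1H-indole | CCCCCCCCCCCCCCCc1c(O[Si](C(C)C)(C(C)C)C(C)C)c2ccccc2n1C | intermediate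
10 | bromoform | BrC(Br)Br | starting material
11 | 1,1-dibromo-2-methyl-1a-pentadecyl-6b-[(triisopropylsilyl)oxy]-1,1a,2,6b-tetrahydrocyclopropa[b]indole (cis-fused, racemic, one enantiomer drawn) | CCCCCCCCCCCCCCC[C@]12N(C)c3ccccc3[C@@]1(O[Si](C(C)C)(C(C)C)C(C)C)C2(Br)Br | intermediate (not isolated)
12 | 3-bromo-1-methyl-2-pentadecyl-4-[(triisopropylsilyl)oxy]quinolin-1-ium bromide | CCCCCCCCCCCCCCCc1c(Br)c(O[Si](C(C)C)(C(C)C)C(C)C)c2ccccc2[n+]1C.[Br-] | intermediate (not isolated)
13 | 3-bromo-1-methyl-2-pentadecylquinolin-4(1H)-one | CCCCCCCCCCCCCCCc1c(Br)c(=O)c2ccccc2n1C | intermediate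
14 | 1-methyl-2-pentadecylquinolin-4(1H)-one | CCCCCCCCCCCCCCCc1cc(=O)c2ccccc2n1C | target

Total step count: 5. Longest linear sequence: 5 steps (1 → 4 → 5 → 9 → 13 → 14).

**Steps most likely to fail**

Step 4 (proposed new method). The alkoxide may strip the silyl group before the carbene adds, after which the free enolate would be alkylated at C2 by the carbene and no ring expansion would occur. The crowded C2=C3 bond may also cyclopropanate too slowly, so that the carbene is lost to side reactions. The fallback uses known chemistry (Witkop oxidation, then Camps cyclisation); it sets out from 5 and rejoins the route at the target 14. Bromine–lithium exchange on 5 (t-BuLi, THF, −78 °C, through 7) and quenching with MeI should give 1,3-dimethyl-2-pentadecyl-1H-indole F1. Oxidative cleavage of its C2=C3 bond (O3, CH2Cl2/MeOH, −78 °C; Me2S) should give N-(2-acetylphenyl)-N-methylhexadecanamide F2. Base (KOtBu, t-BuOH, 80 °C) should then close the ketone enolate onto the amide carbonyl with loss of water, so that the acetyl methyl carbon becomes C3–H and 14 is reached without passing through 13. A strong base is chosen to favour this mode over attack of the amide α-carbon on the ketone.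

Step 3. Oxygen transfer may be incomplete (protonation of 7 back to 4), the electron-rich enolate 8 may be oxidised further by surplus peroxide, or silylation may be slowed by the lithium tert-butoxide formed alongside. The fallback sets out from 5 and rejoins at 9. The aryllithium 7 is quenched with 2-isopropoxy-4,4,5,5-tetramethyl-1,3,2-dioxaborolane to give 1-methyl-2-pentadecyl-3-(4,4,5,5-tetramethyl-1,3,2-dioxaborolan-2-yl)-1H-indole F3, which can be isolated. Oxidation of the C–B bond (H2O2, NaOH, THF/H2O, 0 °C, argon) should give 1-methyl-2-pentadecylindolin-3-one F4 (racemic, the keto form of the indoxyl), carried on crude because it is air-sensitive. Soft enolisation and silylation (TIPSOTf, Et3N, CH2Cl2, 0 °C) should then give 9.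

Step 1. SN2 alkylation by the basic aryllithium may be slow and accompanied by E2 elimination of the long-chain bromide, leaving 1 and an alkene that is hard to separate from the greasy product. The fallback sets out from 1 and rejoins at 4. The lithio compound 3 is added to pentadecanal (THF, −78 °C) to give 1-(1-methyl-1H-indol-2-yl)pentadecan-1-ol F5 (racemic). Acid-catalysed dehydration (TsOH cat., toluene, 80 °C) should give 1-methyl-2-[(E)-pentadec-1-en-1-yl]-1H-indole F6. Hydrogenation (H2, Pd/C (zerovalent palladium on carbon), EtOAc, rt) should then give 4.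

**Further compounds**

F1 | step 4 | 1,3-dimethyl-2-pentadecyl-1H-indole | CCCCCCCCCCCCCCCc1c(C)c2ccccc2n1C
F2 | step 4 | N-(2-acetylphenyl)-N-methylhexadecanamide | CCCCCCCCCCCCCCCC(=O)N(C)c1ccccc1C(C)=O
F3 | step 3 | 1-methyl-2-pentadecyl-3-(4,4,5,5-tetramethyl-1,3,2-dioxaborolan-2-yl)-1H-indole | CCCCCCCCCCCCCCCc1c(B2OC(C)(C)C(C)(C)O2)c2ccccc2n1C
F4 | step 3 | 1-methyl-2-pentadecylindolin-3-one (racemic) | CCCCCCCCCCCCCCCC1N(C)c2ccccc2C1=O
F5 | step 1 | 1-(1-methyl-1H-indol-2-yl)pentadecan-1-ol (racemic) | CCCCCCCCCCCCCCC(O)c1cc2ccccc2n1C
F6 | step 1 | 1-methyl-2-[(E)-pentadec-1-en-1-yl]-1H-indole | CCCCCCCCCCCCC/C=C/c1cc2ccccc2n1C
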